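**Plan**

- Retrosynthesis first removes two benzyl groups (ring A phenol, ring B carboxyl), then cuts two bonds at the stereogenic carbon C2: the C2–O bond to ring B and the C2–CH2OH bond.
- What permits this double cut: C2 carries the ring A aroyl carbonyl, the ring B aryloxy oxygen and the hydroxymethyl carbon, so it is the carbon of a ketocarbene caught between a phenol O–H and formaldehyde.
- Forward, both aryl rings come intact from syringic acid: ring A is taken to a benzyl-protected terminal diazoketone, ring B to benzyl syringate.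
- The three-carbon chain is then joined in one operation from diazoketone, phenol and monomeric formaldehyde; no ring is formed anywhere in the route.
- The single (R) stereocentre is set in that operation by a chiral phosphoric acid working alongside Rh2(OAc)4, and is kept by a base-free hydrogenolysis at the end.

Key step: step 5

Assumption: the sense of induction cannot be read from precedent, so the route is written for the phosphoric acid enantiomer that gives the (R)-product; a first chiral HPLC assay shows which one that is.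

**Route**

Step 1
Reactants: 1 syringic acid (4-hydroxy-3,5-dimethoxybenzoic acid); 2 benzyl bromide
Product: 3 benzyl 4-(benzyloxy)-3,5-dimethoxybenzoate
Conditions: BnBr (2.5 equiv), K2CO3 (3 equiv), DMF, 60 °C
Reagents that add atoms: benzyl bromide (2), BrCc1ccccc1
Why: Williamson ether synthesis and carboxylate O-alkylation run together, K2CO3 in DMF ionising both the acid and the 2,6-dimethoxyphenol and the benzylic bromide being reactive enough in SN2 to alkylate even the flanked phenoxide on warming.

Step 2
Reactants: 3 benzyl 4-(benzyloxy)-3,5-dimethoxybenzoate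
Product: 4 4-(benzyloxy)-3,5-dimethoxybenzoic acid
Conditions: NaOH (3 equiv), THF/MeOH/H2O, 60 °C; then 1 M HCl
Reagents that add atoms: sodium hydroxide, [Na+].[OH-]
Why: Ester saponification (BAc2) frees the carboxylic acid while the aryl benzyl ether, which offers hydroxide no point of attack, stays in place.

Step 3
Reactants: 4 4-(benzyloxy)-3,5-dimethoxybenzoic acid; 5 trimethylsilyldiazomethane
Product: 7 1-[4-(benzyloxy)-3,5-dimethoxyphenyl]-2-diazoethan-1-one, via acid chloride 6 (not isolated)
Conditions: (COCl)2, cat. DMF, CH2Cl2, 0 °C → rt, evaporate; then TMSCHN2 (2 equiv, 2 M in hexanes), THF/MeCN (1:1), 0 °C → rt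
Reagents that add atoms: trimethylsilyldiazomethane (5), C[Si](C)(C)C=[N+]=[N-]
Why: Vilsmeier-catalysed acid chloride formation followed by acylation of trimethylsilyldiazomethane (the first stage of an Arndt–Eistert homologation) gives the terminal diazoketone after chloride takes the silyl group from the acyldiazonium intermediate, and neither stage touches the benzyl ether or the methoxy groups.

Step 4
Reactants: 1 syringic acid; 2 benzyl bromide
Product: 8 benzyl 4-hydroxy-3,5-dimethoxybenzoate (benzyl syringate)
Conditions: BnBr (1.05 equiv), KHCO3 (1.2 equiv), DMF, 40 °C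
Reagents that add atoms: benzyl bromide (2), BrCc1ccccc1
Why: Chemoselective SN2 alkylation of the carboxylate only, since hydrogencarbonate ionises the acid but not the phenol, whose oxygen is moreover screened by the two ortho methoxy groups.

Step 5
Reactants: 7 1-[4-(benzyloxy)-3,5-dimethoxyphenyl]-2-diazoethan-1-one; 8 benzyl 4-hydroxy-3,5-dimethoxybenzoate; 9 formaldehyde (monomer, freshly cracked from paraformaldehyde)
Product: 11 benzyl 4-{[(2R)-1-[4-(benzyloxy)-3,5-dimethoxyphenyl]-3-hydroxy-1-oxopropan-2-yl]oxy}-3,5-dimethoxybenzoate, via (Z)-enol 10 (not isolated)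
Conditions: Rh2(OAc)4 (2 mol%), 3,3'-bis(2,4,6-triisopropylphenyl)-1,1'-binaphthyl-2,2'-diyl hydrogen phosphate (10 mol%, the enantiomer that gives the (R)-product), 8 (1.5 equiv), CH2O gas (about 5 equiv, argon stream), 4 Å molecular sieves, CH2Cl2, −10 °C, 7 added by syringe pump over 4 h
Reagents that add atoms: formaldehyde (9), C=O
Why: Proposed new method: Rh2(OAc)4 turns 7 into an electrophilic rhodium ketocarbenoid, the phenolic oxygen of 8 adds to it, and the oxonium ylide so formed passes its proton to the carbonyl oxygen and leaves the metal as (Z)-enol 10; the phosphoric acid then holds 10 and formaldehyde through its P=O and P–OH sites so that aldol C–C bond formation overtakes the usual 1,2-proton shift. The closest known reaction type is the Rh2(OAc)4 and chiral phosphoric acid three-component aldol-type trapping of oxonium ylides or enols, made from diazo compounds and alcohols, by aldehydes; what is untested is the trio of a 2,6-dimethoxyphenol, a terminal aryl diazoketone and formaldehyde. No ring is closed: the C–O(aryl) bond and the C–CH2OH bond are both formed at the former diazo carbon. The one new stereocentre is set in the aldol event, where the chiral pocket of the binaphthyl phosphate shields one face of the bound enol and so decides the (R) configuration. The step needs O–H capture by the phenol to beat capture of the carbenoid by water, formaldehyde or the product alcohol, and C–C trapping to beat protonation: sieves and anhydrous monomeric formaldehyde keep water out, slow addition of 7 into excess 8 keeps the free carbenoid and the product alcohol scarce, the methoxy-blocked ortho and ester-blocked para positions of 8 leave oxygen as its only nucleophilic site, and the electron-rich ring A enol paired with the small, highly electrophilic formaldehyde favours the aldol path.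

Step 6
Reactants: 11 benzyl 4-{[(2R)-1-[4-(benzyloxy)-3,5-dimethoxyphenyl]-3-hydroxy-1-oxopropan-2-yl]oxy}-3,5-dimethoxybenzoate
Product: 12 4-{[(2R)-3-hydroxy-1-(4-hydroxy-3,5-dimethoxyphenyl)-1-oxopropan-2-yl]oxy}-3,5-dimethoxybenzoic acid
Conditions: H2 (1 atm), 10% Pd/C, EtOAc, rt
Reagents that add atoms: none
Why: Catalytic hydrogenolysis cleaves the benzyl ester and the aryl benzyl ether, both among the fastest O-benzyl groups to go at 1 atm, in a neutral medium with no base, so the enolisable and retro-aldol-prone stereocentre keeps its configuration, and the reaction is stopped once two equivalents of H2 are taken up to spare the aryl ketone and the α-aryloxy C–O bond.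

**Compound list**

1 | syringic acid (4-hydroxy-3,5-dimethoxybenzoic acid) | COc1cc(C(=O)O)cc(OC)c1O | starting material
2 | benzyl bromide | BrCc1ccccc1 | starting material
3 | benzyl 4-(benzyloxy)-3,5-dimethoxybenzoate | COc1cc(C(=O)OCc2ccccc2)cc(OC)c1OCc1ccccc1 | intermediate
4 | 4-(benzyloxy)-3,5-dimethoxybenzoic acid | COc1cc(C(=O)O)cc(OC)c1OCc1ccccc1 | intermediate
5 | trimethylsilyldiazomethane | C[Si](C)(C)C=[N+]=[N-] | starting material
6 | 4-(benzyloxy)-3,5-dimethoxybenzoyl chloride (not isolated) | COc1cc(C(=O)Cl)cc(OC)c1OCc1ccccc1 | intermediate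
7 | 1-[4-(benzyloxy)-3,5-dimethoxyphenyl]-2-diazoethan-1-one | COc1cc(C(=O)C=[N+]=[N-])cc(OC)c1OCc1ccccc1 | intermediate
8 | benzyl 4-hydroxy-3,5-dimethoxybenzoate (benzyl syringate) | COc1cc(C(=O)OCc2ccccc2)cc(OC)c1O | intermediate
9 | formaldehyde (monomer, generated from commercial paraformaldehyde) | C=O | starting material
10 | benzyl 4-({(Z)-2-[4-(benzyloxy)-3,5-dimethoxyphenyl]-2-hydroxyethenyl}oxy)-3,5-dimethoxybenzoate (enol, not isolated) | COc1cc(/C(O)=C/Oc2c(OC)cc(C(=O)OCc3ccccc3)cc2OC)cc(OC)c1OCc1ccccc1 | intermediate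
11 | benzyl 4-{[(2R)-1-[4-(benzyloxy)-3,5-dimethoxyphenyl]-3-hydroxy-1-oxopropan-2-yl]oxy}-3,5-dimethoxybenzoate | COc1cc(C(=O)[C@@H](CO)Oc2c(OC)cc(C(=O)OCc3ccccc3)cc2OC)cc(OC)c1OCc1ccccc1 | intermediate
12 | 4-{[(2R)-3-hydroxy-1-(4-hydroxy-3,5-dimethoxyphenyl)-1-oxopropan-2-yl]oxy}-3,5-dimethoxybenzoic acid | COc1cc(C(=O)[C@@H](CO)Oc2c(OC)cc(C(=O)O)cc2OC)cc(OC)c1O | target

**Count**

Total steps: 6. Longest linear sequence: 5 steps (steps 1, 2, 3, 5, 6 from syringic acid); step 4 is a one-step branch.

**Steps most likely to fail**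

1. Step 5. Proton transfer to the enol may outrun its capture by formaldehyde, so that only plain O–H insertion occurs. Facial control on so small an electrophile may be poor, or eroded by an uncatalysed background addition. The carbenoid may also be consumed by formaldehyde, by its hemiformal with the phenol, or by the primary hydroxyl of the product. The fallback uses known chemistry, sets out from 7 and 8, and returns at 11.
   - Aqueous HBr (48%, Et2O, 0 °C) converts 7 into the bromoketone 1-[4-(benzyloxy)-3,5-dimethoxyphenyl]-2-bromoethan-1-one F1.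
   - Phenol 8 is alkylated with it (K2CO3, acetone, 50 °C) to the aryloxy ketone benzyl 4-{2-[4-(benzyloxy)-3,5-dimethoxyphenyl]-2-oxoethoxy}-3,5-dimethoxybenzoate F2.
   - A base-mediated aldol addition to aqueous formaldehyde (1.2 equiv, K2CO3, EtOH/acetone, rt) gives racemic benzyl 4-{[1-[4-(benzyloxy)-3,5-dimethoxyphenyl]-3-hydroxy-1-oxopropan-2-yl]oxy}-3,5-dimethoxybenzoate F3.
   - Preparative HPLC on an amylose tris(3,5-dimethylphenylcarbamate) phase separates 11 from its antipode, benzyl 4-{[(2S)-1-[4-(benzyloxy)-3,5-dimethoxyphenyl]-3-hydroxy-1-oxopropan-2-yl]oxy}-3,5-dimethoxybenzoate F4, which is set aside.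

2. Step 6. Reductive cleavage of the ketone-activated C–O(aryl) bond, or over-reduction of the aryl ketone, may compete with debenzylation. The fallback takes the ketone out of play during hydrogenolysis; it sets out from 11 and returns at 12.
   - Luche reduction (NaBH4, CeCl3·7H2O, MeOH, −40 °C) gives the diol benzyl 4-{[(2R)-1-[4-(benzyloxy)-3,5-dimethoxyphenyl]-1,3-dihydroxypropan-2-yl]oxy}-3,5-dimethoxybenzoate F5, as C1 epimers of no consequence.
   - Hydrogenolysis (H2, 10% Pd/C, EtOAc/MeOH, rt) then meets an unactivated alkyl aryl ether and should give 4-{[(2R)-1,3-dihydroxy-1-(4-hydroxy-3,5-dimethoxyphenyl)propan-2-yl]oxy}-3,5-dimethoxybenzoic acid F6.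
   - DDQ (1.1 equiv, 1,4-dioxane, rt) dehydrogenates only the 4-hydroxybenzylic carbinol, restoring the ketone without touching C2 and giving 12.

3. Step 3. Hydrogen chloride formed during acylation may convert part of the diazoketone into the chloromethyl ketone, or the electron-rich aroyl chloride may acylate the silyl diazoalkane too slowly. The fallback replaces acylation of a diazoalkane by diazo transfer to a ketone; it sets out from 4 and returns at 7.
   - MeLi (2.2 equiv, THF, 0 °C) converts acid 4 into the methyl ketone 1-[4-(benzyloxy)-3,5-dimethoxyphenyl]ethan-1-one F7.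
   - Detrifluoroacetylative diazo transfer (LiN(SiMe3)2, THF, −78 °C; CF3CO2CH2CF3; then MsN3, Et3N, H2O, MeCN, rt) passes through the diketone 1-[4-(benzyloxy)-3,5-dimethoxyphenyl]-4,4,4-trifluorobutane-1,3-dione F8, which is not isolated, and should deliver 7.

**Further compounds**

F1 | step 5 | 1-[4-(benzyloxy)-3,5-dimethoxyphenyl]-2-bromoethan-1-one | COc1cc(C(=O)CBr)cc(OC)c1OCc1ccccc1
F2 | step 5 | benzyl 4-{2-[4-(benzyloxy)-3,5-dimethoxyphenyl]-2-oxoethoxy}-3,5-dimethoxybenzoate | COc1cc(C(=O)COc2c(OC)cc(C(=O)OCc3ccccc3)cc2OC)cc(OC)c1OCc1ccccc1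
F3 | step 5 | racemic benzyl 4-{[1-[4-(benzyloxy)-3,5-dimethoxyphenyl]-3-hydroxy-1-oxopropan-2-yl]oxy}-3,5-dimethoxybenzoate | COc1cc(C(=O)C(CO)Oc2c(OC)cc(C(=O)OCc3ccccc3)cc2OC)cc(OC)c1OCc1ccccc1
F4 | step 5 | benzyl 4-{[(2S)-1-[4-(benzyloxy)-3,5-dimethoxyphenyl]-3-hydroxy-1-oxopropan-2-yl]oxy}-3,5-dimethoxybenzoate | COc1cc(C(=O)[C@H](CO)Oc2c(OC)cc(C(=O)OCc3ccccc3)cc2OC)cc(OC)c1OCc1ccccc1
F5 | step 6 | benzyl 4-{[(2R)-1-[4-(benzyloxy)-3,5-dimethoxyphenyl]-1,3-dihydroxypropan-2-yl]oxy}-3,5-dimethoxybenzoate (C1 epimers) | COc1cc(C(O)[C@@H](CO)Oc2c(OC)cc(C(=O)OCc3ccccc3)cc2OC)cc(OC)c1OCc1ccccc1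
F6 | step 6 | 4-{[(2R)-1,3-dihydroxy-1-(4-hydroxy-3,5-dimethoxyphenyl)propan-2-yl]oxy}-3,5-dimethoxybenzoic acid (C1 epimers) | COc1cc(C(O)[C@@H](CO)Oc2c(OC)cc(C(=O)O)cc2OC)cc(OC)c1O
F7 | step 3 | 1-[4-(benzyloxy)-3,5-dimethoxyphenyl]ethan-1-one | COc1cc(C(C)=O)cc(OC)c1OCc1ccccc1
F8 | step 3 | 1-[4-(benzyloxy)-3,5-dimethoxyphenyl]-4,4,4-trifluorobutane-1,3-dione | COc1cc(C(=O)CC(=O)C(F)(F)F)cc(OC)c1OCc1ccccc1
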